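**Retrosynthetic overview**

1. Target 12 ⇐ 11 by cross-metathesis; the bridgehead prenyl group is carried as an (E)-but-2-enyl group so that the quaternary ring carbon stays stereogenic until the bicycle is closed.
2. 11 ⇐ 9 by closing the five-membered ring last: 5-exo oxidative radical cyclization of the methyl-bearing ring carbon onto the prenyl group, with O2 capture giving the tertiary alcohol.
3. 9 ⇐ 8 by a dearomative aromatic Claisen rearrangement that creates the quaternary stereocenter by 1,3-chirality transfer from an (S)-but-3-en-2-yl aryl ether.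
4. 8 ⇐ 2,4,6-trihydroxytoluene, (R)-2-methylbutanoic acid (side-chain stereocenter bought), (R)-but-3-en-2-ol (source of the three ring stereocenters) and prenyl bromide.
5. Ring order: the six-membered ring is bought as the arene and dearomatized in step 4; the cyclopentane ring of the bicyclo[3.2.1]octane is formed in step 5.

Assumption: each β-triketone is drawn as one enol tautomer, and stereodescriptors refer to the tautomer drawn.

**Route**

Step 1
Reactants: 1 2,4,6-trihydroxytoluene; 2 (R)-2-methylbutanoic acid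
Product: 4 (2R)-2-methyl-1-(2,4,6-trihydroxy-3-methylphenyl)butan-1-one, via (R)-2-methylbutanoyl chloride 3 (not isolated)
Conditions: (COCl)2, cat. DMF, CH2Cl2, 0 °C to rt; then 1, AlCl3, PhNO2, 0 °C to rt
Reagents that add atoms: none
Why: Friedel–Crafts acylation of the highly activated arene at one of its two equivalent free positions, under non-basic conditions that leave the bought α-stereocenter untouched.

Step 2
Reactants: 4 (2R)-2-methyl-1-(2,4,6-trihydroxy-3-methylphenyl)butan-1-one; 5 (R)-but-3-en-2-ol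
Product: 6 (2R)-1-{4-[(2S)-but-3-en-2-yloxy]-2,6-dihydroxy-3-methylphenyl}-2-methylbutan-1-one
Conditions: PPh3, DIAD, THF, 0 °C to rt
Reagents that add atoms: none
Why: Mitsunobu etherification of the most acidic hydroxyl (para to the ketone, not hydrogen-bonded to it), with SN2 inversion turning the (R)-carbinol into the (S)-ether.

Step 3
Reactants: 6 (2R)-1-{4-[(2S)-but-3-en-2-yloxy]-2,6-dihydroxy-3-methylphenyl}-2-methylbutan-1-one; 7 prenyl bromide (1-bromo-3-methylbut-2-ene)
Product: 8 (2R)-1-{4-[(2S)-but-3-en-2-yloxy]-2,6-dihydroxy-3-methyl-5-(3-methylbut-2-en-1-yl)phenyl}-2-methylbutan-1-one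
Conditions: KOH (1.1 equiv), H2O, 0 °C, 2 h
Reagents that add atoms: none
Why: C-alkylation of the phenoxide at the only free ring carbon (ortho to the phenoxide oxygen), run cold so the allylic aryl ether does not rearrange; no stereocenter is formed.

Step 4
Reactants: 8 (2R)-1-{4-[(2S)-but-3-en-2-yloxy]-2,6-dihydroxy-3-methyl-5-(3-methylbut-2-en-1-yl)phenyl}-2-methylbutan-1-one
Product: 9 (6R)-6-[(2E)-but-2-en-1-yl]-3,5-dihydroxy-4-methyl-2-[(2R)-2-methylbutanoyl]-6-(3-methylbut-2-en-1-yl)cyclohexa-2,4-dien-1-one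
Conditions: PhMe, 120 °C, sealed tube, 4 h
Reagents that add atoms: none
Why: dearomative aromatic Claisen rearrangement ([3,3]-sigmatropic) through a chair transition state with the ether methyl group equatorial, which delivers the butenyl group to one face of the prenyl-bearing ortho carbon, sets the quaternary stereocenter as (6R) by 1,3-chirality transfer from the (S)-ether carbon and gives the (E)-alkene.

Step 5
Reactants: 9 (6R)-6-[(2E)-but-2-en-1-yl]-3,5-dihydroxy-4-methyl-2-[(2R)-2-methylbutanoyl]-6-(3-methylbut-2-en-1-yl)cyclohexa-2,4-dien-1-one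
Product: 11 (1R,5R,6R)-1-[(2E)-but-2-en-1-yl]-4-hydroxy-6-(2-hydroxypropan-2-yl)-5-methyl-3-[(2R)-2-methylbutanoyl]bicyclo[3.2.1]oct-3-ene-2,8-dione, via tertiary hydroperoxide 10 (not isolated)
Conditions: Mn(OAc)3·2H2O (20 mol %), air, AcOH, rt; then PPh3
Reagents that add atoms: dioxygen, O=O
Why: manganese triacetate-mediated oxidative 5-exo-trig radical cyclization of the methyl-bearing triketone carbon onto the more electron-rich trisubstituted prenyl alkene, in which the tether from the quaternary carbon fixes the new methyl bridgehead, the CMe2 radical is expected to sit exo (away from the enolized diketone bridge) to set C6, and O2 capture followed by PPh3 reduction gives the tertiary alcohol.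

Step 6
Reactants: 11 (1R,5R,6R)-1-[(2E)-but-2-en-1-yl]-4-hydroxy-6-(2-hydroxypropan-2-yl)-5-methyl-3-[(2R)-2-methylbutanoyl]bicyclo[3.2.1]oct-3-ene-2,8-dione
Product: 12 (1R,5R,6R)-4-hydroxy-6-(2-hydroxypropan-2-yl)-5-methyl-3-[(2R)-2-methylbutanoyl]-1-(3-methylbut-2-en-1-yl)bicyclo[3.2.1]oct-3-ene-2,8-dione
Conditions: second-generation Grubbs catalyst RuCl2(=CHPh)(PCy3)(H2IMes) (10 mol %), 2-methylbut-2-ene, CH2Cl2, 40 °C
Reagents that add atoms: 2-methylbut-2-ene, CC=C(C)C
Why: olefin cross-metathesis exchanges the ethylidene terminus of the bridgehead butenyl group for isopropylidene to give the prenyl group without touching any stereocenter.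

**Compound list**

1 | 2,4,6-trihydroxytoluene | Cc1c(O)cc(O)cc1O | starting material
2 | (R)-2-methylbutanoic acid | CC[C@@H](C)C(O)=O | starting material
3 | (R)-2-methylbutanoyl chloride | CC[C@@H](C)C(Cl)=O | intermediate
4 | (2R)-2-methyl-1-(2,4,6-trihydroxy-3-methylphenyl)butan-1-one | CC[C@@H](C)C(=O)c1c(O)c(C)c(O)cc1O | intermediate
5 | (R)-but-3-en-2-ol | C[C@@H](O)C=C | starting material
6 | (2R)-1-{4-[(2S)-but-3-en-2-yloxy]-2,6-dihydroxy-3-methylphenyl}-2-methylbutan-1-one | CC[C@@H](C)C(=O)c1c(O)c(C)c(O[C@@H](C)C=C)cc1O | intermediate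
7 | prenyl bromide (1-bromo-3-methylbut-2-ene) | CC(C)=CCBr | starting material
8 | (2R)-1-{4-[(2S)-but-3-en-2-yloxy]-2,6-dihydroxy-3-methyl-5-(3-methylbut-2-en-1-yl)phenyl}-2-methylbutan-1-one | CC[C@@H](C)C(=O)c1c(O)c(C)c(O[C@@H](C)C=C)c(CC=C(C)C)c1O | intermediate
9 | (6R)-6-[(2E)-but-2-en-1-yl]-3,5-dihydroxy-4-methyl-2-[(2R)-2-methylbutanoyl]-6-(3-methylbut-2-en-1-yl)cyclohexa-2,4-dien-1-one | CC[C@@H](C)C(=O)C1=C(O)C(C)=C(O)[C@@](C/C=C/C)(CC=C(C)C)C1=O | intermediate
10 | (1R,5R,6R)-1-[(2E)-but-2-en-1-yl]-6-(2-hydroperoxypropan-2-yl)-4-hydroxy-5-methyl-3-[(2R)-2-methylbutanoyl]bicyclo[3.2.1]oct-3-ene-2,8-dione | CC[C@@H](C)C(=O)C1=C(O)[C@]2(C)C(=O)[C@@](C/C=C/C)(C[C@H]2C(C)(C)OO)C1=O | intermediate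
11 | (1R,5R,6R)-1-[(2E)-but-2-en-1-yl]-4-hydroxy-6-(2-hydroxypropan-2-yl)-5-methyl-3-[(2R)-2-methylbutanoyl]bicyclo[3.2.1]oct-3-ene-2,8-dione | CC[C@@H](C)C(=O)C1=C(O)[C@]2(C)C(=O)[C@@](C/C=C/C)(C[C@H]2C(C)(C)O)C1=O | intermediate
12 | (1R,5R,6R)-4-hydroxy-6-(2-hydroxypropan-2-yl)-5-methyl-3-[(2R)-2-methylbutanoyl]-1-(3-methylbut-2-en-1-yl)bicyclo[3.2.1]oct-3-ene-2,8-dione | CC[C@@H](C)C(=O)C1=C(O)[C@]2(C)C(=O)[C@@](CC=C(C)C)(C[C@H]2C(C)(C)O)C1=O | target

**Totals**

Total step count: 6. Longest linear sequence: 6 steps (1 → 4 → 6 → 8 → 9 → 11 → 12).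

**Steps most likely to fail, with fallbacks**

Step 3 (C-prenylation next to the allylic ether). O-alkylation, double alkylation or an early shift of the ether could lower the yield. The fallback reverses the order and sets out from 4: prenylation of 4 with 7 (KOH, H2O, 0 °C) gives (2R)-2-methyl-1-[2,4,6-trihydroxy-3-methyl-5-(3-methylbut-2-en-1-yl)phenyl]butan-1-one F1. Mitsunobu etherification of its para hydroxyl with 5 (PPh3, DIAD, THF) then returns to the route at 8.

Step 4 (Claisen rearrangement). The butenyl group can also migrate to the methyl-bearing ortho carbon; that regioisomer is separated and re-heated, since the shifts are reversible. Reversible shifts of the prenyl group could also erode the chirality transfer. The fallback gives up the transfer and sets out from 6: heating 6 in PhMe moves the butenyl group to the free ring carbon and gives (2R)-1-{3-[(2E)-but-2-en-1-yl]-2,4,6-trihydroxy-5-methylphenyl}-2-methylbutan-1-one F2. Alkylative dearomatization of F2 with 7 (NaOMe, MeOH, 0 °C) gives 9 together with its (6S)-epimer F3. The two are diastereomers because of the (2R)-acyl group and are separated by preparative HPLC, returning to the route at 9.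

Step 5 (radical cyclization). Attack on the butenyl group, endo closure at C6, or oxygenation of the triketone carbon before cyclization are the likely failures. The fallback is polar and sets out from 9: mCPBA (1 equiv, NaHCO3, CH2Cl2, 0 °C) epoxidizes the trisubstituted alkene to the (2R)-epoxide (6R)-6-[(2E)-but-2-en-1-yl]-6-{[(2R)-3,3-dimethyloxiran-2-yl]methyl}-3,5-dihydroxy-4-methyl-2-[(2R)-2-methylbutanoyl]cyclohexa-2,4-dien-1-one F4 and its (2S)-epoxide epimer F5. K2CO3 in MeOH then opens F4 by 5-exo attack of the methyl-bearing carbon at the secondary epoxide carbon with inversion, returning to the route at 11. F5 cannot give the exo isomer and is removed, so this fallback loses about half the material.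

**Further compounds**

F1 | step 3 | (2R)-2-methyl-1-[2,4,6-trihydroxy-3-methyl-5-(3-methylbut-2-en-1-yl)phenyl]butan-1-one | CC[C@@H](C)C(=O)c1c(O)c(C)c(O)c(CC=C(C)C)c1O
F2 | step 4 | (2R)-1-{3-[(2E)-but-2-en-1-yl]-2,4,6-trihydroxy-5-methylphenyl}-2-methylbutan-1-one | CC[C@@H](C)C(=O)c1c(O)c(C)c(O)c(C/C=C/C)c1O
F3 | step 4 | (6S)-6-[(2E)-but-2-en-1-yl]-3,5-dihydroxy-4-methyl-2-[(2R)-2-methylbutanoyl]-6-(3-methylbut-2-en-1-yl)cyclohexa-2,4-dien-1-one | CC[C@@H](C)C(=O)C1=C(O)C(C)=C(O)[C@](C/C=C/C)(CC=C(C)C)C1=O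
F4 | step 5 | (6R)-6-[(2E)-but-2-en-1-yl]-6-{[(2R)-3,3-dimethyloxiran-2-yl]methyl}-3,5-dihydroxy-4-methyl-2-[(2R)-2-methylbutanoyl]cyclohexa-2,4-dien-1-one | CC[C@@H](C)C(=O)C1=C(O)C(C)=C(O)[C@@](C/C=C/C)(C[C@@H]2C(C)(C)O2)C1=O
F5 | step 5 | (6R)-6-[(2E)-but-2-en-1-yl]-6-{[(2S)-3,3-dimethyloxiran-2-yl]methyl}-3,5-dihydroxy-4-methyl-2-[(2R)-2-methylbutanoyl]cyclohexa-2,4-dien-1-one | CC[C@@H](C)C(=O)C1=C(O)C(C)=C(O)[C@@](C/C=C/C)(C[C@H]2C(C)(C)O2)C1=O
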